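**Retrosynthetic overview**

1. Numbering: ring A (cyclohexane) is C10 (methyl C14, vinyl C1=C2), C5 (acrolein unit C4, C3, C15), C6 (O6 angelate), C7, C8 (O8), C9 (O9 2-methylbutanoate); ring B (lactone) is C7, C11 (=C13), C12, O8, C8. The strategy rests on the trans-diequatorial C8/C9 diol of ring A with the C6 oxygen two carbons away: these are the C5/C4 diol and C1 of (−)-quinic acid, so ring A is bought and C10/C5 become the β/α carbons of a diacetal-locked enone.
2. Endgame disconnections: O9 ester (last); lactone C12–O8 (closed when the diacetal comes off); C15 aldehyde from the isopropenyl methyl; O6 angelate; C11=C13 (Mannich methylenation); C6–H (hydride); C7–C11 (enolate alkylation).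
3. Key disconnections C10–C14 and C5–C4: copper-catalysed conjugate methylation of the 10-vinyl enone and, in the same flask, palladium-catalysed alkenylation of the enolate with 2-bromopropene. C5 is then adjusted by kinetic protonation of the dienolate.
4. The 10-vinyl enone comes from quinic acid by diacetalisation, ester reduction, glycol cleavage, elimination, vinyl cuprate addition and Saegusa oxidation.
5. Ring order: ring A comes from the chiral pool and is never opened; ring B is the only ring closed (step 15).

Key step: step 7

Remark on the chemistry: read from the SMILES, the 2-methylbutanoate stereocentre is R, so (R)-2-methylbutanoic acid is used; it and angelic acid are assumed to be purchasable. "Up" below means the face of ring A that carries C14.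

**Route**

Step 1
Reactants: 1 (−)-quinic acid; 2 butane-2,3-dione
Product: 3 methyl quinate 4,5-(butane-2,3-diacetal) (quinic acid numbering; 1-OH and 3-OH free)
Conditions: HC(OMe)3, MeOH, camphorsulfonic acid (cat.), reflux
Reagents that add atoms: methanol, CO; trimethyl orthoformate, COC(OC)OC
Why: Fischer esterification and butane-2,3-diacetal formation run together, the diacetal taking the only trans-diequatorial vicinal diol (target O8/O9) with both methoxy groups axial under anomeric control.

Step 2
Reactants: 3 methyl quinate diacetal
Product: 4 diacetal triol (CH2OH and OH on C6, axial OH on C10)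
Conditions: NaBH4, MeOH, 0 °C to rt
Reagents that add atoms: none
Why: Borohydride reduction of an α-hydroxy ester to the 1,2-diol, which touches no stereocentre.

Step 3
Reactants: 4 diacetal triol
Product: 5 diacetal β-hydroxy ketone (C6 ketone, axial 10-OH)
Conditions: NaIO4, H2O/MeOH, 0 °C to rt
Reagents that add atoms: none
Why: Periodate glycol cleavage of the only free vicinal diol gives the C6 ketone and formaldehyde.

Step 4
Reactants: 5 diacetal β-hydroxy ketone
Product: 7 diacetal enone (C5=C10, C6=O), via C10 mesylate 6 (not isolated)
Conditions: MsCl, Et3N, CH2Cl2, 0 °C to rt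
Reagents that add atoms: none
Why: Mesylation of the axial β-hydroxyl and E1cB elimination give the enone, while the equatorial diacetal oxygen on C8 at the other β-position is a poor leaving group and stays.

Step 5
Reactants: 7 diacetal enone; 8 vinylmagnesium bromide
Product: 9 C10-vinyl C5=C6 trimethylsilyl enol ether
Conditions: CuBr·SMe2 (10 mol%), Me3SiCl, THF, −78 °C; Et3N quench
Reagents that add atoms: chlorotrimethylsilane, C[Si](C)(C)Cl
Why: Copper-catalysed conjugate addition of the Grignard reagent with in situ silylation gives the regiodefined silyl enol ether; the vinyl group should enter axially at C10, but this centre is erased in step 6.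

Step 6
Reactants: 9 C10-vinyl silyl enol ether
Product: 10 diacetal 10-vinyl enone (C1=C2–C10=C5–C6=O)
Conditions: Pd(OAc)2 (10 mol%), O2 (1 atm), DMSO, rt
Reagents that add atoms: none
Why: Saegusa oxidation, in which divalent palladium forms the C5 palladium enolate, β-hydride elimination of H10 restores the enone with the vinyl group on C10, and O2 returns zerovalent palladium to the divalent state.

Step 7
Reactants: 10 diacetal 10-vinyl enone; 11 2-bromopropene
Product: 14 C6 ketone with C14 axial on C10 and C4 axial on C5, via bromomagnesium enolate 12 (not isolated), via chlorozinc enolate 13 (not isolated)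
Conditions: Cu(OTf)2 (5 mol%), 1,3-dimesitylimidazolium chloride (6 mol%), CH3MgBr (1.3 equiv), Et2O, −30 °C; ZnCl2 (1.5 equiv), THF, 0 °C; 11 (2 equiv), Pd2(dba)3 (2.5 mol%), P(t-Bu)3 (10 mol%), 40 °C
Reagents that add atoms: methylmagnesium bromide, C[Mg]Br
Why: Proposed new method: a methylcopper–carbene species formed from CH3MgBr, Cu(OTf)2 and 1,3-dimesitylimidazol-2-ylidene adds to C10 of the dienone (π-complex, bond formation at the β-carbon, reductive elimination) to give magnesium enolate 12, ZnCl2 turns it into zinc enolate 13, zerovalent palladium inserts into the C–Br bond of 11, and transmetallation then reductive elimination from the C5-bound palladium enolate makes C5–C4. The closest known reactions are the copper–carbene-catalysed 1,4-addition of Grignard reagents to 3-alkenyl cyclohexenones, which gives vinyl-bearing quaternary centres, and the palladium-catalysed α-alkenylation of preformed ketone enolates with alkenyl bromides; new is their merger in one flask at an α-carbon next to a fresh quaternary centre. No ring is closed. C10 is set by stereoelectronic axial attack on the half-chair that the trans-fused diacetal holds rigid, so C14 ends axial, cis to O9 and trans to O8; at C5 the palladium fragment should approach anti to that axial methyl, which places C4 axial and cis to the vinyl group, and this centre is put right in step 8. The step needs 1,4- over 1,6-addition, which the carbene ligand on copper should secure, and C5 over C7 alkenylation, which follows because the conjugate addition makes the C5=C6 enolate regiospecifically and no C6=C7 enolate (the one that could expel O8) is formed.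

Step 8
Reactants: 14 C5-epimeric ketone
Product: 16 C6 ketone with C4 equatorial on C5 (cis to C14, trans to vinyl), via potassium dienolate 15 (not isolated)
Conditions: KOt-Bu (1.5 equiv), t-BuOH/THF, 0 °C; inverse quench into AcOH/THF, −78 °C
Reagents that add atoms: none
Why: Thermodynamic deprotonation removes the doubly activated C5–H to give the extended enolate, and kinetic α-protonation of this dienolate (deconjugative protonation) should deliver the proton axially from the face anti to the axial C14 methyl, leaving C4 equatorial.

Step 9
Reactants: 16 C6 ketone; 17 tert-butyl bromoacetate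
Product: 19 keto ester with CH2CO2t-Bu axial on C7 (cis to O8), via lithium enolate 18 (not isolated)
Conditions: LiN(i-Pr)2 (1.1 equiv), THF, −78 °C (ketone added to base); 17, DMPU, −78 to −40 °C; AcOH, −78 °C
Reagents that add atoms: none
Why: Kinetic deprotonation takes the open C7 methylene rather than the tertiary, neopentyl-type C5–H, and SN2 alkylation of the enolate proceeds axially through a chair-like transition state on the face anti to the axial C14 methyl, setting C7, while the equatorial C8–O bond lies near the nodal plane of the enolate and should not be expelled.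

Step 10
Reactants: 19 keto ester
Product: 20 hydroxy ester with axial 6-OH (cis to C14, trans-diaxial to the C7 side chain)
Conditions: LiBH(s-Bu)3, THF, −78 °C; H2O
Reagents that add atoms: none
Why: The bulky borohydride attacks the ketone along the equatorial trajectory because the axial C14 methyl screens the other face, which sets C6 with an axial hydroxyl that cannot lactonise onto the trans-diaxial ester, and the tert-butyl ester is not reduced at this temperature.

Step 11
Reactants: 20 hydroxy ester
Product: 24 tert-butyl acrylate (C11=C13) with free 6-OH, via dilithio ester enolate 21 (not isolated), via Mannich base 22 (not isolated), via ammonium iodide 23 (not isolated)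
Conditions: LiN(i-Pr)2 (2.3 equiv), THF, −78 °C; CH2=NMe2+ I−, −78 °C to rt; aqueous work-up; MeI, MeOH, rt; NaHCO3 (aq), CH2Cl2
Reagents that add atoms: N,N-dimethylmethyleneiminium iodide (Eschenmoser's salt), C=[N+](C)C.[I-]
Why: Eschenmoser methylenation, in which the ester enolate (O6 carried as its lithium alkoxide) undergoes a Mannich reaction and N-methylation then E1cB loss of trimethylamine gives the acrylate, so the transient C11 centre becomes sp2.

Step 12
Reactants: 24 tert-butyl acrylate; 25 angelic acid
Product: 27 C6 angelate, via mixed anhydride 26 (not isolated)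
Conditions: 25, 2,4,6-trichlorobenzoyl chloride, Et3N, toluene, rt; then 24, toluene, 80 °C
Reagents that add atoms: none
Why: Yamaguchi esterification, in which the hindered axial alcohol attacks the angeloyl carbonyl because the aroyl carbonyl is shielded by its two ortho chlorines, and leaving out a nucleophilic catalyst limits Z to E isomerisation to the tiglate.

Step 13
Reactants: 27 C6 angelate
Product: 28 C15 allylic alcohol (CH2=C(CH2OH) on C5)
Conditions: SeO2 (0.5 equiv), t-BuOOH, CH2Cl2, 0 °C to rt
Reagents that add atoms: selenium dioxide, O=[Se]=O; tert-butyl hydroperoxide, CC(C)(C)OO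
Why: SeO2 allylic oxidation (ene reaction then [2,3]-sigmatropic shift) should pick the electron-rich isopropenyl group over the electron-poor acrylate and angelate and the vinyl group that has no allylic hydrogen, and the C15 methyl over the hindered tertiary C5–H.

Step 14
Reactants: 28 C15 allylic alcohol
Product: 29 enal (C15 aldehyde)
Conditions: Dess–Martin periodinane, CH2Cl2, 0 °C to rt
Reagents that add atoms: none
Why: Dess–Martin oxidation of the primary allylic alcohol to the enal under near-neutral conditions that leave the esters and the diacetal alone.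

Step 15
Reactants: 29 enal
Product: 31 α-methylene lactone with free equatorial 9-OH, via dihydroxy acid 30 (not isolated)
Conditions: TFA/H2O (9:1), CH2Cl2, 0 °C to rt; concentrate from toluene
Reagents that add atoms: none
Why: Aqueous acid hydrolyses the diacetal and cleaves the tert-butyl ester by alkyl–oxygen fission, and the acrylic acid closes ring B by 5-exo-trig lactonisation onto the cis O8, the only hydroxyl within reach because O9 is trans and 1,3 to C7 and O6 is acylated; the isopropenyl group is by now an acid-stable enal.

Step 16
Reactants: 31 hydroxy lactone; 32 (R)-2-methylbutanoic acid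
Product: 33 target CNP0295282.1
Conditions: 32, DCC, DMAP (cat.), CH2Cl2, 0 °C
Reagents that add atoms: none
Why: Steglich esterification of the only free hydroxyl, the equatorial 9-OH, at low temperature with catalytic DMAP so that the α-stereocentre of the acid is kept.

**Compound list**

1 | (−)-quinic acid, (1S,3R,4S,5R)-1,3,4,5-tetrahydroxycyclohexanecarboxylic acid | C1[C@H]([C@H]([C@@H](C[C@@]1(C(=O)O)O)O)O)O | starting material
2 | butane-2,3-dione | CC(=O)C(C)=O | starting material
3 | methyl quinate with the trans 4,5-diol bridged as the 2,3-dimethoxybutane-2,3-diyl diacetal (both OMe axial) | O[C@@H]1C[C@@](O)(C(=O)OC)C[C@H]2O[C@](C)(OC)[C@@](C)(OC)O[C@H]12 | intermediate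
4 | diacetal triol (ester of 3 reduced to CH2OH) | O[C@@H]1C[C@@](O)(CO)C[C@H]2O[C@](C)(OC)[C@@](C)(OC)O[C@H]12 | intermediate
5 | diacetal β-hydroxy ketone (C6 ketone, axial 10-OH) | O[C@@H]1CC(=O)C[C@H]2O[C@](C)(OC)[C@@](C)(OC)O[C@H]12 | intermediate
6 | C10 mesylate of 5 | CS(=O)(=O)O[C@@H]1CC(=O)C[C@H]2O[C@](C)(OC)[C@@](C)(OC)O[C@H]12 | intermediate (not isolated)
7 | diacetal enone (C5=C10, C6=O; O8/O9 trans-diequatorial) | C1=CC(=O)C[C@H]2O[C@](C)(OC)[C@@](C)(OC)O[C@H]12 | intermediate
8 | vinylmagnesium bromide | C=C[Mg]Br | starting material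
9 | C5=C6 trimethylsilyl enol ether with axial vinyl on C10 | C=C[C@@H]1C=C(O[Si](C)(C)C)C[C@H]2O[C@](C)(OC)[C@@](C)(OC)O[C@H]12 | intermediate
10 | diacetal 10-vinyl enone (key-step precursor) | C=CC1=CC(=O)C[C@H]2O[C@](C)(OC)[C@@](C)(OC)O[C@H]12 | intermediate
11 | 2-bromopropene | CC(Br)=C | starting material
12 | bromomagnesium C5=C6 enolate with C10 (axial methyl, equatorial vinyl) | C=C[C@@]1(C)C=C(O[Mg]Br)C[C@H]2O[C@](C)(OC)[C@@](C)(OC)O[C@H]12 | intermediate (not isolated)
13 | chlorozinc C5=C6 enolate | C=C[C@@]1(C)C=C(O[Zn]Cl)C[C@H]2O[C@](C)(OC)[C@@](C)(OC)O[C@H]12 | intermediate (not isolated)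
14 | C6 ketone, C14 axial on C10, isopropenyl axial on C5 (cis to vinyl) | C=C[C@@]1(C)[C@@H](C(C)=C)C(=O)C[C@H]2O[C@](C)(OC)[C@@](C)(OC)O[C@H]12 | intermediate
15 | potassium dienolate of 14 (C5=C6 enolate conjugated with the isopropenyl group) | C=C[C@@]1(C)C(C(C)=C)=C(O[K])C[C@H]2O[C@](C)(OC)[C@@](C)(OC)O[C@H]12 | intermediate (not isolated)
16 | C6 ketone, isopropenyl equatorial on C5 (cis to C14, trans to vinyl) | C=C[C@@]1(C)[C@H](C(C)=C)C(=O)C[C@H]2O[C@](C)(OC)[C@@](C)(OC)O[C@H]12 | intermediate
17 | tert-butyl bromoacetate | CC(C)(C)OC(=O)CBr | starting material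
18 | lithium C6=C7 enolate of 16 | C=C[C@@]1(C)[C@H](C(C)=C)C(O[Li])=C[C@H]2O[C@](C)(OC)[C@@](C)(OC)O[C@H]12 | intermediate (not isolated)
19 | keto ester, CH2CO2t-Bu axial on C7 (cis to O8, trans to the C5 isopropenyl) | C=C[C@@]1(C)[C@H](C(C)=C)C(=O)[C@@H](CC(=O)OC(C)(C)C)[C@H]2O[C@](C)(OC)[C@@](C)(OC)O[C@H]12 | intermediate
20 | hydroxy ester, axial 6-OH (cis to C14) | C=C[C@@]1(C)[C@H](C(C)=C)[C@H](O)[C@@H](CC(=O)OC(C)(C)C)[C@H]2O[C@](C)(OC)[C@@](C)(OC)O[C@H]12 | intermediate
21 | dilithio species of 20 (O6 alkoxide and ester enolate) | C=C[C@@]1(C)[C@H](C(C)=C)[C@H](O[Li])[C@@H](C=C(O[Li])OC(C)(C)C)[C@H]2O[C@](C)(OC)[C@@](C)(OC)O[C@H]12 | intermediate (not isolated)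
22 | Mannich base (CH2NMe2 on C11, C11 epimers) | C=C[C@@]1(C)[C@H](C(C)=C)[C@H](O)[C@@H](C(CN(C)C)C(=O)OC(C)(C)C)[C@H]2O[C@](C)(OC)[C@@](C)(OC)O[C@H]12 | intermediate (not isolated)
23 | trimethylammonium iodide of 22 | C=C[C@@]1(C)[C@H](C(C)=C)[C@H](O)[C@@H](C(C[N+](C)(C)C)C(=O)OC(C)(C)C)[C@H]2O[C@](C)(OC)[C@@](C)(OC)O[C@H]12.[I-] | intermediate (not isolated)
24 | tert-butyl acrylate (C11=C13) with free axial 6-OH | C=C[C@@]1(C)[C@H](C(C)=C)[C@H](O)[C@@H](C(=C)C(=O)OC(C)(C)C)[C@H]2O[C@](C)(OC)[C@@](C)(OC)O[C@H]12 | intermediate
25 | angelic acid, (Z)-2-methylbut-2-enoic acid | C/C=C(/C)C(=O)O | starting material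
26 | angelic 2,4,6-trichlorobenzoic anhydride | C/C=C(/C)C(=O)OC(=O)c1c(Cl)cc(Cl)cc1Cl | intermediate (not isolated)
27 | C6 angelate of 24 | C=C[C@@]1(C)[C@H](C(C)=C)[C@H](OC(=O)/C(C)=C\C)[C@@H](C(=C)C(=O)OC(C)(C)C)[C@H]2O[C@](C)(OC)[C@@](C)(OC)O[C@H]12 | intermediate
28 | C15 allylic alcohol | C=C[C@@]1(C)[C@H](C(=C)CO)[C@H](OC(=O)/C(C)=C\C)[C@@H](C(=C)C(=O)OC(C)(C)C)[C@H]2O[C@](C)(OC)[C@@](C)(OC)O[C@H]12 | intermediate
29 | enal (C15 aldehyde), diacetal and tert-butyl acrylate intact | C=C[C@@]1(C)[C@H](C(=C)C=O)[C@H](OC(=O)/C(C)=C\C)[C@@H](C(=C)C(=O)OC(C)(C)C)[C@H]2O[C@](C)(OC)[C@@](C)(OC)O[C@H]12 | intermediate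
30 | 8,9-dihydroxy acrylic acid | C=C[C@@]1(C)[C@H](C(=C)C=O)[C@H](OC(=O)/C(C)=C\C)[C@@H](C(=C)C(=O)O)[C@@H](O)[C@@H]1O | intermediate (not isolated)
31 | cis-fused α-methylene lactone (C12–O8) with free 9-OH | C=C[C@@]1(C)[C@H](C(=C)C=O)[C@H](OC(=O)/C(C)=C\C)[C@H]2C(=C)C(=O)O[C@H]2[C@@H]1O | intermediate
32 | (R)-2-methylbutanoic acid | CC[C@@H](C)C(=O)O | starting material
33 | CNP0295282.1 | C=C[C@@]1(C)[C@H](C(=C)C=O)[C@H](OC(=O)/C(C)=C\C)[C@H]2C(=C)C(=O)O[C@H]2[C@@H]1OC(=O)[C@H](C)CC | target

**Step count**

Total steps: 16. Longest linear sequence: 16 steps, from 1 to 33.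

**Steps most likely to fail**

Step 7 (new method). The methyl group may add 1,6 to the vinyl terminus or transfer slowly to the hindered C10, and transmetallation or reductive elimination at the congested C5 may stall in the presence of magnesium salts, so that the enolate is only protonated on work-up. The fallback separates the two halves and uses known reactions. It sets out from 10: the copper–carbene-catalysed 1,4-addition of CH3MgBr is run alone and the enolate is quenched with Me3SiCl/Et3N to isolate the C5=C6 trimethylsilyl enol ether F1. F1 is then coupled with 11 under Pd2(dba)3/P(t-Bu)3 in the presence of Bu3SnF, which forms the tin enolate in the flask; palladium-catalysed alkenylation of tin enolates with 1-bromoalkenes is established. The fallback returns to the route at 14, and step 8 follows as written.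

Step 9. Proton transfer may move the enolate to the more acidic C5 position, the C7 enolate may expel O8 and open the diacetal, or the electrophile may enter from the wrong face or twice. The fallback avoids a free C7 enolate. It sets out from 16: LiN(i-Pr)2 with Me3SiCl already present (internal quench, THF, −78 °C) gives the kinetic C6=C7 trimethylsilyl enol ether F2. Cyclopropanation of this most electron-rich alkene with tert-butyl diazoacetate and Rh2(OAc)4, on the face anti to the axial C14 methyl, gives the siloxycyclopropane ester F3. Fluoride-induced ring opening of this donor–acceptor cyclopropane (Et3N·3HF, THF) breaks the C6–C11 bond and gives the γ-keto ester, with C7 fixed by the face of cyclopropanation. The fallback returns to the route at 19.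

Step 12. Acylation of the axial 6-OH, which sits 1,3-diaxial to C14, may be incomplete, and forcing it may isomerise the angeloyl group to tigloyl. The fallback builds the Z-alkene on the molecule. It sets out from 24: esterification with 2-(diphenoxyphosphoryl)propanoic acid (DCC, DMAP, CH2Cl2; this acid has no alkene geometry to lose, so forcing is allowed) gives the C6 phosphonopropanoate F4. A Z-selective Horner–Wadsworth–Emmons olefination of F4 with acetaldehyde (NaH, THF, −78 °C; diaryl phosphonates favour Z-enoates) gives the angelate. The fallback returns to the route at 27.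

**Further compounds**

F1 | step 7 | C5=C6 trimethylsilyl enol ether of the C10 methyl adduct | C=C[C@@]1(C)C=C(O[Si](C)(C)C)C[C@H]2O[C@](C)(OC)[C@@](C)(OC)O[C@H]12
F2 | step 9 | C6=C7 trimethylsilyl enol ether of 16 | C=C[C@@]1(C)[C@H](C(C)=C)C(O[Si](C)(C)C)=C[C@H]2O[C@](C)(OC)[C@@](C)(OC)O[C@H]12
F3 | step 9 | C6/C7 siloxycyclopropane tert-butyl ester (C11 bridging on the face anti to C14, ester epimers) | C=C[C@@]1(C)[C@H](C(C)=C)[C@@]3(O[Si](C)(C)C)C(C(=O)OC(C)(C)C)[C@H]3[C@H]2O[C@](C)(OC)[C@@](C)(OC)O[C@H]12
F4 | step 12 | C6 2-(diphenoxyphosphoryl)propanoate of 24 | C=C[C@@]1(C)[C@H](C(C)=C)[C@H](OC(=O)C(C)P(=O)(Oc3ccccc3)Oc3ccccc3)[C@@H](C(=C)C(=O)OC(C)(C)C)[C@H]2O[C@](C)(OC)[C@@](C)(OC)O[C@H]12
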